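Slowness marks this flask of G and E: Z reads 23% of the G charge after 8.00 min, but 40% after 50.0 min, and the questions concern 1.5 h.

- delta: G 0.010 M; E 0.81 mM; the very flask that is asked about, followed so far
- flask: G 0.010 M; E 0.81 mM; time 1.5 h

delta run (percent of the G charged)

| time / min | Z / % | G / % |
|---|---|---|
| 8.00 | 23 | 83 |
| 15.0 | 27 | 71 |
| 25.0 | 34 | 69 |
| 30.0 | 34 | 62 |
| 40.0 | 37 | 62 |
| 50.0 | 40 | 60 |

(standard deviation of a reading: 2 percentage points)

- the average divides the monomer in chains by the number of chains begun, living and dead together
- steps thought possible: Z + X -> G + X; G + E -> L; G + X -> Z + X; G + E -> X + Z; 2 X -> D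
- the earlier runs do not show the number of chains; that part of a forecast is a guess

- whether the average number of monomer units in a chain (chains begun, living or dead) reaches 5.0 by 1.5 h (no / yes)
- average number of monomer units in a chain (chains begun, living or dead) at 1.5 h

The bench rule allows at most one chain per E, so the average length (the number-average degree of polymerisation) is at least the Z fraction times the ratio of G charged to E charged, 12.3. Read backwards, length 5.0 times E charged over G charged gives 40.5%, the floor fraction: the Z fraction at which the wanted length is reached even if every E begins a chain. Above the floor the answer is yes, whatever share of E begins chains. Below it the answer hangs on the chain count, which the readings do not show.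

The last Z reading of this flask stands 0.5 percentage points under the floor, less than the scatter of 2 points, so that reading cannot be told from the floor. The Z readings gained 6 points over their last 20.0 min, more than that gap, and 40.0 min remain, so this reckoning expects yes.

The forecast also says yes, with length 6.2 in a range of 5.2 to 9: “Reaching 5.0 needs only about 40.5% Z even with every E used, so it is very likely reached.”

The simulation gives yes, with length 5.75.

    Z + X → G + X, rate k1*[X] as long as [Z] is above zero (k = 0.00480 s⁻¹)
    G + E → L (k = 0.110 M⁻¹ s⁻¹)
    G + X → Z + X, rate k3*[X]*[G] (k = 1.10 M⁻¹ s⁻¹)
    G + E → X + Z (k = 1.60 M⁻¹ s⁻¹)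
    2 X → D (k = 0.840 M⁻¹ s⁻¹)

In the flask, G + E into X + Z had half of its turnover up to the asked time behind it by 0.693 min, and E stood at 0.0358% of its charge at 0.150 h, with L at 0.521% of the G charge. G into Z and Z into G ran on with X, which fell from 59.8% of the E charge at 0.150 h to 12.1% at 1.50 h while D grew, and Z stood at 43.6% at 1.50 h, 3.1 points above the floor. Length 5.0 came at 0.751 h with Z at 37.9%, under the floor, and L then held 6.43% of the E charge, so the floor with that share taken out is 37.9%.

Readings and results stem from a simulated flask for an exercise, noise included.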